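## Structural features

Compound 19 is a 1-aryl-1,2-dihydronaphthalene of the cyclolignan type. Ring A is a 6,7-dimethoxybenzo ring, and the fused ring B carries on consecutive carbons a 4-hydroxy-3-methoxyphenyl (guaiacyl) group at C1, a hydroxymethyl group at C2, a formyl group at C3 of the C3=C4 alkene, and the styrenic CH at C4. C1 (S) and C2 (R) are the only stereocentres; they are neighbours and their substituents are trans. C1 is a diarylmethine whose two aryl groups are both electron-rich alkoxybenzenes, so its configuration has to be imposed by a catalyst. The fragile elements are: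
- the enal, which also forbids a late hydrogenation;
- the γ-hydroxy aldehyde relation between C2–CH2OH and the C3 formyl group, which invites lactol formation;
- the free phenol para to the C1–H bond;
- the dihydronaphthalene itself, which can aromatise or shift its alkene to C2=C3 under forcing acid or base, with loss of C2.

The real difficulty is absolute and relative control of the C1/C2 pair while C2 and C3 are kept at different oxidation levels (CH2OH and CHO). The key step exploits the fact that C1 and C2 are vicinal sp3 carbons: C1 bears two different aryl groups (ring A and guaiacyl), and C2 bears C3 and a one-carbon alcohol that is the homologue of a C–B bond. Guaiacyl and C3 can therefore be added anti across the C1=C2 bond of a ring A (E)-styrenyl boronate. Ring B is then closed without touching either centre, by aldol condensation of the C3 acetaldehyde arm onto a formyl group on ring A (C4).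

## Logic of the disconnections

19 ⇒ 18 ⇒ 17. The C3=C4 bond of 19 is the retron of an aldol condensation and leads to 18; masking both formyl groups of 18 as cyclic acetals gives 17. This is the one ring bond whose formation creates no stereocentre and leaves C3 and C4 at the required oxidation levels. The bicycle becomes an open diarylmethane that already holds the C1/C2 pair. The forward step must hydrolyse two acetals and condense an enolisable aldehyde onto a deactivated aryl aldehyde, although 18 rests largely as its lactol, and it must not aromatise ring B.

17 ⇒ 16. The phenolic O–H is traced back to an O–benzyl bond, because the phenol cannot be free during the organometallic steps. Placing the cleavage before ring closure allows plain hydrogenolysis, since no alkene is present yet. The demand is selectivity over the benzylic C–O bonds of the aryl acetal.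

16 ⇒ 15 ⇒ 14. The C2–CH2OH bond is cut: the hydroxymethyl group is the oxidised, one-carbon-homologated image of a C2–B bond. This turns C2 into a secondary boronate, which is exactly what a 1,2-metallate shift produces. The forward steps must add a carbenoid to a crowded boron, insert only once, and migrate with retention.

14 ⇒ 13 ⇒ 7 + 12 + 11. Two bonds are cut at once, C2–C3 and C1–guaiacyl, which takes the molecule apart into three fragments of similar size and removes both stereocentres. The forward step needs face selection on the alkene of 13, a stereospecific anti addition, and 1,2-migration in preference to direct coupling at boron. For that reason 7 carries a more hindered diol on boron than the usual tetramethyl one, 11 is a triflate, and halide has to be scavenged.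

7 ⇒ 2 + 6. The aryl–vinyl bond is cut, a Heck retron that delivers the E geometry. The demand is alkene insertion and not transmetallation of the boronate.

6 ⇒ 4 + 5, and 4 ⇒ 3. The B–O bonds are exchanged, and the two C–CH3 bonds of 4 are cut back to a 1,2-dione. The only demand is the cis relation of the hydroxyl groups, without which no chelate can form.

2 ⇒ 1, and 11 ⇒ 10 ⇒ 9 ⇒ 8. These are an acetal C–O cut, an O–S cut, and an aryl C–O bond traced back to a formyl group by oxidative aryl migration. All are functional-group operations on purchasable arenes; 12 is bought.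

## Other disconnections considered

Alternative 1: The cut takes C4 out as a one-carbon unit, breaking C3–C4 and C4–C4a. It leaves the β-(diarylmethyl)butyrolactone A2, in which ring A is a plain 3,4-dimethoxyphenyl group and the guaiacyl oxygen is a tosylate. In the forward key step the enolate of A2 would be formylated at C3 with a formate ester and cyclodehydrated with acid in the same operation, the new carbon attacking ring A para to a methoxy group, to give the butenolide-fused dihydronaphthalene A1.
- In its favour: cheap reagents and no transition metal. Ring A needs no ortho handle, and on this point it is better than the chosen plan. The closing position is activated while the tosylate switches off the other ring, and C1 and C2 are left alone.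
- Against it here: the step creates neither stereocentre, so the C1/C2 pair of A2 needs its own asymmetric synthesis, which is the actual problem of 19. A1 holds C3 at the carboxylic level inside a lactone, so 19 would require a half-reduction to the lactol without over-reduction, then detosylation under conditions an enal tolerates poorly. The alkylidene lactone of A1 can also slip to the endocyclic C2=C3 butenolide or aromatise, which would erase C2.
- Comparison: both plans close ring B at C3–C4 onto ring A, the alternative by electrophilic substitution and the chosen plan by aldol condensation onto a formyl group. The alternative's key step should be at least as robust mechanistically, and it is equal in being a single flask. It carries no stereochemical information, whereas step 7 creates both centres and two skeletal bonds. With the asymmetric route to A2 and the redox and deprotection steps after A1, the whole sequence should be longer than the ten steps planned here.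

Alternative 2: The cut is the C1–C2 bond. The precursor is the racemic sulfone A4, a ring A (E)-arylidenesuccinate whose ortho substituent is a (4-hydroxy-3-methoxyphenyl)(sulfonyl)methyl group. In the forward step a chiral quaternary ammonium phase-transfer catalyst and aqueous hydroxide would expel sulfinate from A4. The C2 dienolate would then add in 1,6 fashion to the exocyclic carbon C1 of the resulting quinone methide unit, closing ring B to the diester A3.
- In its favour: ring B and both centres in one metal-free operation. The phenol emerges free, so the guaiacyl ring needs no protecting group, which is better than the chosen plan (step 9 and the benzyl group). C2 is α to an ester, so the trans relation can settle thermodynamically. A4 should be reachable by condensation chemistry in a step count equal to or lower than that of 7 plus 11.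
- Against it here: control of C1 would rest on ion pairing in an intramolecular cyclisation that can also run without the catalyst in the basic medium. The same base can move the alkene of A3 to C2=C3 or cause aromatisation. A3 has C2 and C3 both as methyl esters, so the end game needs reduction of both and selective oxidation of the allylic alcohol beside a phenol that is itself oxidisable at C1.
- Comparison: the alternative forms the C1–C2 bond that the chosen plan never breaks, and has ring A joined to C4 from the start. Step 7 takes its absolute sense from a ligand-bound metal in an inner-sphere cycle and its relative sense from a stereospecific anti addition; the alternative relies on a looser ion pair and on equilibration. Up to the ring closure the alternative is probably equal or slightly better in step count. It loses that in the redox correction, which the chosen plan avoids because 14 already holds C2 and C3 at levels that convert directly into CH2OH and CHO.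

Alternative 3: The cut removes C1–C2 and C3–C4 together, a retro-Diels–Alder that leaves the 2-benzylbenzaldehyde A6 and dimethyl fumarate A7. In the forward step irradiation of A6 would give its photoenol by a 1,5-hydrogen shift from the diarylmethane carbon to the excited carbonyl. This hydroxy-o-quinodimethane would add to A7 held on a chiral titanium TADDOLate Lewis acid, giving the tetralin A5 with four contiguous stereocentres.
- In its favour: it is the most convergent of the four plans, with two skeletal bonds, ring B and the C1/C2 pair in one step. The precursor needs no boron and no triflate and should take about three steps, so it is better than the chosen plan on convergence and on the way to the key step. The 2,3-trans relation is copied from A7, and the C4 hydroxyl is placed for dehydration to C3=C4.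
- Against it here: the chiral Lewis acid must outrun addition of the free photoenol to unbound A7 and is usually needed in large amount. The configuration at C1 depends on which way the guaiacyl group turns in the dienol, which the catalyst does not control directly. The electron-rich aldehyde may photoenolise inefficiently. After A5 there remain dehydration, reduction of two esters, selective allylic oxidation and a debenzylation that cannot be a hydrogenolysis once the alkene exists.
- Comparison: the alternative builds ring B in the stereo-defining step, whereas the chosen plan separates the two tasks. The cycloaddition is as well founded mechanistically as the conjunctive coupling for relative configuration, but less secure for absolute configuration. The total step count should be about equal, with the alternative shorter before its key step and longer after it (four operations against the three of steps 8 to 10).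

Key step: step 7

Assumption: the (Sp,Sp) antipode of the MandyPhos ligand, (S,S)-1,1'-bis[bis(4-methoxy-3,5-dimethylphenyl)phosphino]-2,2'-bis[(R)-(dimethylamino)(phenyl)methyl]ferrocene, is taken to place palladium on the Re face of C1 of 13; if a trial coupling shows the opposite sense, the (Rp,Rp) antipode is used and nothing else changes.

Assumption: 12 is used as the purchasable THF solution, titrated before use; B(mac) denotes the cyclic boronic ester of the cis diol 4.

## Route

Step 1
Reactants: 1 2-bromo-4,5-dimethoxybenzaldehyde
Product: 2 2-(2-bromo-4,5-dimethoxyphenyl)-1,3-dioxolane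
Conditions: HOCH2CH2OH (3 equiv), p-TsOH·H2O (5 mol %), toluene, reflux, Dean–Stark
Reagents that add atoms: ethylene glycol, OCCO
Why: Acid-catalysed acetalisation driven by azeotropic removal of water; the dioxolane masks the future C4 formyl group through the organometallic and peroxide steps.

Step 2
Reactants: 3 acenaphthoquinone (acenaphthylene-1,2-dione)
Product: 4 cis-1,2-dimethyl-1,2-dihydroacenaphthylene-1,2-diol (meso)
Conditions: AlMe3 (2.5 equiv), toluene, 0 °C → rt; aq. KNaC4H4O6 work-up; recrystallisation
Reagents that add atoms: trimethylaluminium, C[Al](C)C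
Why: Twofold 1,2-addition of a methylaluminium reagent to the 1,2-dione; the second methyl should enter anti to the bulky aluminium alkoxide on the neighbouring carbon, which gives the cis diol. Any trans diol cannot chelate boron and is removed by crystallisation.

Step 3
Reactants: 4 cis-1,2-dimethyl-1,2-dihydroacenaphthylene-1,2-diol; 5 dibutyl vinylboronate
Product: 6 vinyl B(mac), 8-ethenyl-6b,9a-dimethyl-6b,9a-dihydroacenaphtho[1,2-d][1,3,2]dioxaborole (cis-fused)
Conditions: toluene, 50 °C, then n-BuOH removed in vacuo
Reagents that add atoms: none
Why: Transesterification of an acyclic boronic ester by a cis-1,2-diol, driven by chelate formation and removal of butanol.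

Step 4
Reactants: 2 2-(2-bromo-4,5-dimethoxyphenyl)-1,3-dioxolane; 6 vinyl B(mac)
Product: 7 8-{(E)-2-[2-(1,3-dioxolan-2-yl)-4,5-dimethoxyphenyl]ethenyl}-6b,9a-dimethyl-6b,9a-dihydroacenaphtho[1,2-d][1,3,2]dioxaborole
Conditions: Pd(OAc)2 (5 mol %), P(t-Bu)3·HBF4 (10 mol %), Cy2NMe (1.5 equiv), toluene, 90 °C
Reagents that add atoms: none
Why: Heck–Mizoroki arylation of a vinylboronic ester: syn carbopalladation at the terminal carbon and syn β-hydride elimination give the E-alkene. The anhydrous amine base and the hindered diol keep transmetallation at boron (Suzuki coupling) slow.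

Step 5
Reactants: 8 4-benzyloxy-3-methoxybenzaldehyde (O-benzylvanillin)
Product: 10 4-benzyloxy-3-methoxyphenol, via aryl formate 9 (not isolated)
Conditions: mCPBA, CH2Cl2, rt; aq. NaHCO3 wash; then Et3N (cat.), MeOH, rt
Reagents that add atoms: mCPBA, OOC(=O)c1cccc(Cl)c1
Why: Dakin-type Baeyer–Villiger oxidation: the electron-rich aryl group migrates to oxygen in the Criegee intermediate to give formate 9, which is methanolysed to the phenol.

Step 6
Reactants: 10 4-benzyloxy-3-methoxyphenol
Product: 11 4-benzyloxy-3-methoxyphenyl trifluoromethanesulfonate
Conditions: Tf2O, pyridine, CH2Cl2, 0 °C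
Reagents that add atoms: trifluoromethanesulfonic anhydride, O=S(=O)(OS(=O)(=O)C(F)(F)F)C(F)(F)F
Why: O-sulfonylation of the phenol; the triflate gives a cationic arylpalladium species with a non-coordinating counter-ion in step 7.

Step 7
Reactants: 7 (E)-styrenyl B(mac) ester; 12 (1,3-dioxolan-2-ylmethyl)magnesium bromide; 11 4-benzyloxy-3-methoxyphenyl trifluoromethanesulfonate
Product: 14 8-[(1S,2S)-1-(4-benzyloxy-3-methoxyphenyl)-1-[2-(1,3-dioxolan-2-yl)-4,5-dimethoxyphenyl]-3-(1,3-dioxolan-2-yl)propan-2-yl]-6b,9a-dimethyl-6b,9a-dihydroacenaphtho[1,2-d][1,3,2]dioxaborole, via magnesium borate 13 (not isolated)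
Conditions: 12 (1.1 equiv), THF, 0 °C → rt; NaOTf (2 equiv), DMSO; then 11 (1.1 equiv), Pd(OAc)2 (3 mol %), (Sp,Sp)-MandyPhos [1,1'-bis(bis(4-methoxy-3,5-dimethylphenyl)phosphino)-2,2'-bis((dimethylamino)(phenyl)methyl)ferrocene] (3.6 mol %), THF/DMSO, 40 °C
Reagents that add atoms: none
Why: Addition of 12 to boron gives the four-coordinate borate 13; NaOTf assists this and removes bromide as NaBr. Oxidative addition of 11 to zerovalent palladium (formed from Pd(OAc)2 and the bisphosphine) gives a cationic divalent arylpalladium triflate that binds the alkene of 13 instead of transmetallating. The π-complex triggers a 1,2-metallate shift: the dioxolanylmethyl group moves from boron to C2 on the face opposite palladium while palladium bonds to C1, and reductive elimination then forms the C1–aryl bond with retention, so guaiacyl and C3 add anti across the E-alkene. The closest known reaction type is the palladium-catalysed enantioselective conjunctive cross-coupling of β-substituted alkenyl boron ate complexes of diol 4, and of Grignard-derived ate complexes, with aryl triflates. No ring is closed. C1 and C2 are both new: their absolute configuration (1S,2S) comes from the ligand, which should select the Re face of C1 for palladium, and their relative configuration from the E geometry of 7 combined with the stereospecific anti addition, which maps onto the trans pair of 19. The step needs 1,2-migration to win over direct transmetallation at boron (Suzuki coupling) and over β-hydride elimination from the benzylic palladium intermediate; the bulky diol blocks the B–O–Pd contact that transmetallation requires, the triflate keeps palladium cationic, and the ferrocenyl bisphosphine speeds reductive elimination.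

Step 8
Reactants: 14 secondary B(mac) boronate
Product: 16 (2S,3S)-3-(4-benzyloxy-3-methoxyphenyl)-3-[2-(1,3-dioxolan-2-yl)-4,5-dimethoxyphenyl]-2-(1,3-dioxolan-2-ylmethyl)propan-1-ol, via homologated boronate 15 (not isolated)
Conditions: BrCH2Cl (2.5 equiv), n-BuLi (2.2 equiv), THF, −78 °C → rt; then 3 M NaOH, 30% H2O2, 0 °C → rt
Reagents that add atoms: bromochloromethane, ClCBr; hydrogen peroxide, OO
Why: Matteson homologation: chloromethyllithium formed in situ adds to boron, and the secondary alkyl group migrates to the CH2 carbon with loss of chloride and retention at C2. Alkaline peroxide then replaces boron by oxygen on the new primary carbon, which is not a stereocentre.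

Step 9
Reactants: 16 benzyl-protected primary alcohol
Product: 17 4-[(1S,2S)-1-[2-(1,3-dioxolan-2-yl)-4,5-dimethoxyphenyl]-2-(1,3-dioxolan-2-ylmethyl)-3-hydroxypropyl]-2-methoxyphenol
Conditions: H2 (1 atm), 10% Pd/C, EtOAc, rt
Reagents that add atoms: none
Why: Heterogeneous hydrogenolysis of the phenolic benzyl ether, placed before the C3=C4 alkene exists; the crowded, ortho-substituted aryl dioxolane should react much more slowly in a neutral solvent.

Step 10
Reactants: 17 phenol bis-acetal
Product: 19 (1S,2R)-1-(4-hydroxy-3-methoxyphenyl)-2-(hydroxymethyl)-6,7-dimethoxy-1,2-dihydronaphthalene-3-carbaldehyde, via hydroxy dialdehyde 18 (not isolated)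
Conditions: 1 M aq. HCl, THF, 40 °C; then Bn2NH·CF3CO2H (20 mol %), toluene, 50 °C
Reagents that add atoms: water, O
Why: Acid hydrolysis of both dioxolanes gives 18, in equilibrium with its five-membered lactol. The enamine of the only enolisable aldehyde then adds to the aryl aldehyde (intramolecular aldol, 6-(enolexo)-exo-trig) and dehydration gives the enal conjugated with ring A. Neither C1–H nor C2–H is activated towards enolisation, so the configuration from step 7 is kept.

## Compound list

1 | 2-bromo-4,5-dimethoxybenzaldehyde | COc1cc(Br)c(C=O)cc1OC | starting material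
2 | 2-(2-bromo-4,5-dimethoxyphenyl)-1,3-dioxolane | COc1cc(Br)c(cc1OC)C1OCCO1 | intermediate
3 | acenaphthoquinone | O=C1C(=O)c2cccc3cccc1c23 | starting material
4 | cis-1,2-dimethyl-1,2-dihydroacenaphthylene-1,2-diol | C[C@]1(O)c2cccc3cccc(c23)[C@@]1(C)O | intermediate
5 | dibutyl vinylboronate | C=CB(OCCCC)OCCCC | starting material
6 | 8-ethenyl-6b,9a-dimethyl-6b,9a-dihydroacenaphtho[1,2-d][1,3,2]dioxaborole (vinyl B(mac), cis-fused) | C=CB1O[C@@]2(C)c3cccc4cccc(c34)[C@@]2(C)O1 | intermediate
7 | 8-{(E)-2-[2-(1,3-dioxolan-2-yl)-4,5-dimethoxyphenyl]ethenyl}-6b,9a-dimethyl-6b,9a-dihydroacenaphtho[1,2-d][1,3,2]dioxaborole | COc1cc(/C=C/B2O[C@@]3(C)c4cccc5cccc(c45)[C@@]3(C)O2)c(cc1OC)C1OCCO1 | intermediate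
8 | 4-benzyloxy-3-methoxybenzaldehyde | COc1cc(C=O)ccc1OCc1ccccc1 | starting material
9 | 4-benzyloxy-3-methoxyphenyl formate | COc1cc(OC=O)ccc1OCc1ccccc1 | intermediate
10 | 4-benzyloxy-3-methoxyphenol | COc1cc(O)ccc1OCc1ccccc1 | intermediate
11 | 4-benzyloxy-3-methoxyphenyl trifluoromethanesulfonate | COc1cc(OS(=O)(=O)C(F)(F)F)ccc1OCc1ccccc1 | intermediate
12 | (1,3-dioxolan-2-ylmethyl)magnesium bromide | Br[Mg]CC1OCCO1 | starting material
13 | bromomagnesium {(E)-2-[2-(1,3-dioxolan-2-yl)-4,5-dimethoxyphenyl]ethenyl}(1,3-dioxolan-2-ylmethyl)borate of diol 4 | COc1cc(/C=C/[B-]2(CC3OCCO3)O[C@@]3(C)c4cccc5cccc(c45)[C@@]3(C)O2)c(cc1OC)C1OCCO1.[Mg+]Br | intermediate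
14 | 8-[(1S,2S)-1-(4-benzyloxy-3-methoxyphenyl)-1-[2-(1,3-dioxolan-2-yl)-4,5-dimethoxyphenyl]-3-(1,3-dioxolan-2-yl)propan-2-yl]-6b,9a-dimethyl-6b,9a-dihydroacenaphtho[1,2-d][1,3,2]dioxaborole | COc1cc([C@H]([C@H](CC2OCCO2)B2O[C@@]3(C)c4cccc5cccc(c45)[C@@]3(C)O2)c2cc(OC)c(OC)cc2C2OCCO2)ccc1OCc1ccccc1 | intermediate
15 | 8-[(2S,3S)-3-(4-benzyloxy-3-methoxyphenyl)-3-[2-(1,3-dioxolan-2-yl)-4,5-dimethoxyphenyl]-2-(1,3-dioxolan-2-ylmethyl)propyl]-6b,9a-dimethyl-6b,9a-dihydroacenaphtho[1,2-d][1,3,2]dioxaborole | COc1cc([C@H]([C@H](CC2OCCO2)CB2O[C@@]3(C)c4cccc5cccc(c45)[C@@]3(C)O2)c2cc(OC)c(OC)cc2C2OCCO2)ccc1OCc1ccccc1 | intermediate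
16 | (2S,3S)-3-(4-benzyloxy-3-methoxyphenyl)-3-[2-(1,3-dioxolan-2-yl)-4,5-dimethoxyphenyl]-2-(1,3-dioxolan-2-ylmethyl)propan-1-ol | COc1cc([C@H]([C@H](CC2OCCO2)CO)c2cc(OC)c(OC)cc2C2OCCO2)ccc1OCc1ccccc1 | intermediate
17 | 4-[(1S,2S)-1-[2-(1,3-dioxolan-2-yl)-4,5-dimethoxyphenyl]-2-(1,3-dioxolan-2-ylmethyl)-3-hydroxypropyl]-2-methoxyphenol | COc1cc([C@H]([C@H](CC2OCCO2)CO)c2cc(OC)c(OC)cc2C2OCCO2)ccc1O | intermediate
18 | 2-[(1S,2S)-1-(4-hydroxy-3-methoxyphenyl)-2-(hydroxymethyl)-4-oxobutyl]-4,5-dimethoxybenzaldehyde (in equilibrium with its lactol) | COc1cc([C@H]([C@H](CC=O)CO)c2cc(OC)c(OC)cc2C=O)ccc1O | intermediate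
19 | (1S,2R)-1-(4-hydroxy-3-methoxyphenyl)-2-(hydroxymethyl)-6,7-dimethoxy-1,2-dihydronaphthalene-3-carbaldehyde | COc1cc([C@H]2c3cc(OC)c(OC)cc3C=C(C=O)[C@@H]2CO)ccc1O | target

## Step count and least certain steps

Total step count: 10. Longest linear sequence: 7 steps (steps 2, 3, 4, 7, 8, 9, 10, from 3 to 19).

Step 7 (key step). The most likely failure is incomplete, reversible borate formation between the weakly nucleophilic β-alkoxy Grignard reagent and the hindered boron of 7. Three-coordinate boronate would then transmetallate directly (Suzuki-type arylation) while residual bromide slows the cationic palladium; the ortho acetal may also erode face selection. The fallback builds the same borate anion from the opposite pair of partners, free of halide. It sets out from 7: iododeboronation (NaOH, I2, THF/H2O) should give 2-{2-[(E)-2-iodoethenyl]-4,5-dimethoxyphenyl}-1,3-dioxolane F1 with retention. Iodine–lithium exchange (t-BuLi, Et2O, −78 °C) and addition of the styrenyllithium to the alkyl boronate 8-(1,3-dioxolan-2-ylmethyl) B(mac) F2 (from 12 and B(OMe)3, then diol 4) should give the lithium borate F3. Coupling of F3 with 11 under the same Pd(OAc)2/ligand system comes back to the route at 14.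

Step 8. The short-lived carbenoid may decompose before it is captured by the crowded boron of 14, and a second insertion into the less hindered 15 may compete. The fallback is a Zweifel olefination followed by oxidative cleavage. It sets out from 14: vinyllithium, then I2 and NaOMe, should give the terminal alkene F4 with retention at C2. Cleavage (OsO4 cat., NaIO4, 2,6-lutidine, dioxane/H2O) gives the α-branched aldehyde F5, which is reduced in the same flask with NaBH4 before it can epimerise. This comes back to the route at 16.

Step 10. Ring closure may stall at the lactol or a mixed cyclic acetal, because the γ-hydroxy aldehyde closes on itself, and prolonged acid could then dehydrate or aromatise ring B. The fallback removes the hydroxyl group from play. It sets out from 17: acetylation (Ac2O, pyridine) gives the diacetate F6. Acid hydrolysis gives the dialdehyde diacetate F7, which cannot lactolise and is condensed with Bn2NH·CF3CO2H to the enal diacetate F8. Methanolysis (K2CO3, MeOH, 0 °C) comes back to the route at 19.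

Step 4. Transmetallation at boron may compete with alkene insertion, transferring the vinyl group, and oxidative addition to the electron-rich, ortho-substituted bromide may be slow. The fallback makes the vinyl-transfer product on purpose. It sets out from 2: Suzuki vinylation (CH2=CHBF3K, PdCl2(dppf), Cs2CO3, THF/H2O) gives 2-(2-ethenyl-4,5-dimethoxyphenyl)-1,3-dioxolane F9. E-selective cross-metathesis of F9 with 6 (second-generation Grubbs catalyst, RuCl2(=CHPh)(PCy3)(H2IMes), CH2Cl2, 40 °C) comes back to the route at 7.

Step 9. The benzylic C–O bonds of the aryl dioxolane may be hydrogenolysed alongside the benzyl ether. The fallback postpones debenzylation and changes its mode. It sets out from 16: the conditions of step 10 give, through the O-benzyl hydroxy dialdehyde F10 (not isolated), the O-benzyl enal F11. Cleavage of the benzyl ether with BCl3 and pentamethylbenzene (CH2Cl2, −78 °C, bicarbonate quench) comes back to the route at 19.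

## Further compounds

F1 | step 7 | 2-{2-[(E)-2-iodoethenyl]-4,5-dimethoxyphenyl}-1,3-dioxolane | COc1cc(/C=C/I)c(cc1OC)C1OCCO1
F2 | step 7 | 8-(1,3-dioxolan-2-ylmethyl)-6b,9a-dimethyl-6b,9a-dihydroacenaphtho[1,2-d][1,3,2]dioxaborole (cis-fused) | C(C1OCCO1)B1O[C@@]2(C)c3cccc4cccc(c34)[C@@]2(C)O1
F3 | step 7 | lithium {(E)-2-[2-(1,3-dioxolan-2-yl)-4,5-dimethoxyphenyl]ethenyl}(1,3-dioxolan-2-ylmethyl)borate of diol 4 | COc1cc(/C=C/[B-]2(CC3OCCO3)O[C@@]3(C)c4cccc5cccc(c45)[C@@]3(C)O2)c(cc1OC)C1OCCO1.[Li+]
F4 | step 8 | 2-{2-[(1S,2R)-1-(4-benzyloxy-3-methoxyphenyl)-2-(1,3-dioxolan-2-ylmethyl)but-3-en-1-yl]-4,5-dimethoxyphenyl}-1,3-dioxolane | COc1cc([C@H]([C@H](CC2OCCO2)C=C)c2cc(OC)c(OC)cc2C2OCCO2)ccc1OCc1ccccc1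
F5 | step 8 | (2S,3S)-3-(4-benzyloxy-3-methoxyphenyl)-3-[2-(1,3-dioxolan-2-yl)-4,5-dimethoxyphenyl]-2-(1,3-dioxolan-2-ylmethyl)propanal | COc1cc([C@H]([C@H](CC2OCCO2)C=O)c2cc(OC)c(OC)cc2C2OCCO2)ccc1OCc1ccccc1
F6 | step 10 | 4-[(1S,2S)-3-acetoxy-1-[2-(1,3-dioxolan-2-yl)-4,5-dimethoxyphenyl]-2-(1,3-dioxolan-2-ylmethyl)propyl]-2-methoxyphenyl acetate | COc1cc([C@H]([C@H](CC2OCCO2)COC(C)=O)c2cc(OC)c(OC)cc2C2OCCO2)ccc1OC(C)=O
F7 | step 10 | 4-[(1S,2S)-2-(acetoxymethyl)-1-(2-formyl-4,5-dimethoxyphenyl)-4-oxobutyl]-2-methoxyphenyl acetate | COc1cc([C@H]([C@H](CC=O)COC(C)=O)c2cc(OC)c(OC)cc2C=O)ccc1OC(C)=O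
F8 | step 10 | 4-[(1S,2R)-2-(acetoxymethyl)-3-formyl-6,7-dimethoxy-1,2-dihydronaphthalen-1-yl]-2-methoxyphenyl acetate | COc1cc([C@H]2c3cc(OC)c(OC)cc3C=C(C=O)[C@@H]2COC(C)=O)ccc1OC(C)=O
F9 | step 4 | 2-(2-ethenyl-4,5-dimethoxyphenyl)-1,3-dioxolane | COc1cc(C=C)c(cc1OC)C1OCCO1
F10 | step 9 | 2-[(1S,2S)-1-(4-benzyloxy-3-methoxyphenyl)-2-(hydroxymethyl)-4-oxobutyl]-4,5-dimethoxybenzaldehyde | COc1cc([C@H]([C@H](CC=O)CO)c2cc(OC)c(OC)cc2C=O)ccc1OCc1ccccc1
F11 | step 9 | (1S,2R)-1-(4-benzyloxy-3-methoxyphenyl)-2-(hydroxymethyl)-6,7-dimethoxy-1,2-dihydronaphthalene-3-carbaldehyde | COc1cc([C@H]2c3cc(OC)c(OC)cc3C=C(C=O)[C@@H]2CO)ccc1OCc1ccccc1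
A1 | alternative 1 | (3aR,4S)-6,7-dimethoxy-4-[3-methoxy-4-(4-methylbenzenesulfonyloxy)phenyl]-3a,4-dihydronaphtho[2,3-c]furan-1(3H)-one | COc1cc([C@H]2c3cc(OC)c(OC)cc3C=C4C(=O)OC[C@H]24)ccc1OS(=O)(=O)c1ccc(C)cc1
A2 | alternative 1 | (4S)-4-{(R)-(3,4-dimethoxyphenyl)[3-methoxy-4-(4-methylbenzenesulfonyloxy)phenyl]methyl}oxolan-2-one | COc1cc([C@H]([C@H]2COC(=O)C2)c2ccc(OC)c(OC)c2)ccc1OS(=O)(=O)c1ccc(C)cc1
A3 | alternative 2 | dimethyl (1S,2R)-1-(4-hydroxy-3-methoxyphenyl)-6,7-dimethoxy-1,2-dihydronaphthalene-2,3-dicarboxylate | COc1cc([C@H]2c3cc(OC)c(OC)cc3C=C(C(=O)OC)[C@@H]2C(=O)OC)ccc1O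
A4 | alternative 2 | dimethyl (E)-2-{2-[(4-hydroxy-3-methoxyphenyl)(4-methylbenzenesulfonyl)methyl]-4,5-dimethoxybenzylidene}butanedioate (racemic at the sulfonyl-bearing carbon) | COC(=O)C/C(C(=O)OC)=C\c1cc(OC)c(OC)cc1C(c1ccc(O)c(OC)c1)S(=O)(=O)c1ccc(C)cc1
A5 | alternative 3 | dimethyl (1S,2R,3S,4S)-1-(4-benzyloxy-3-methoxyphenyl)-4-hydroxy-6,7-dimethoxy-1,2,3,4-tetrahydronaphthalene-2,3-dicarboxylate | COc1cc([C@H]2c3cc(OC)c(OC)cc3[C@@H](O)[C@@H](C(=O)OC)[C@@H]2C(=O)OC)ccc1OCc1ccccc1
A6 | alternative 3 | 2-(4-benzyloxy-3-methoxybenzyl)-4,5-dimethoxybenzaldehyde | COc1cc(Cc2cc(OC)c(OC)cc2C=O)ccc1OCc1ccccc1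
A7 | alternative 3 | dimethyl fumarate | COC(=O)/C=C/C(=O)OC
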